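Count first.

| flask | substrate | remark | time |
|---|---|---|---|
| beta | 0.38 M | run made earlier |  |
| theta | 1.7 M | run made earlier |  |
| winter | 0.30 M |  | 6.0 min |
| autumn | 0.60 M |  | 6.0 min |
| dawn | 1.2 M |  | 6.0 min |

| beta: time / min | beta: product / % | theta: time / min | theta: product / % |
|---|---|---|---|
| 0.833 | 45.7 | 1.50 | 87.7 |
| 2.00 | 67.0 | 3.00 | 94.1 |
| 4.00 | 78.7 | 5.00 | 96.5 |
| 6.00 | 85.1 | 6.00 | 97.3 |

(each reading ± 0.5 percentage points)

- percent here means substrate units held: one product counts as two
- "hardly changes" means that all values lie within two and a half points (for a concentration: within two and a half percent of the largest)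

- [product] at the end for winter, autumn, dawn, in this order
- the shape of the row from first to last (falls all the way / hardly changes / rises all the way / rises, then falls / falls, then rises)

- A bench rule comes from these two runs, where two substrate go at each turn: at equal minutes, the substrate left differs less than the charge does. After 6.00 min, the readings put beta at 0.0566 M and theta at 0.0459 M, a ratio of 1.23, though theta's charge is 4.47 times beta's.
- With beta's remainder, the rule takes the substrate used, divides by two for product, and gives 0.122 M for winter and 0.572 M for dawn.
- Beta's reading gives 5.71 after 6.00 min in the turnover count N, charged substrate over substrate left, minus one.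
- My own reckoning lets N grow with charge × time. Theta at 1.50 min then expects 13.5% left, and the reading is 12.3%, with a scatter of 0.5 percentage points.
- Scaling by charge gives N of 4.51 for winter, 9.02 for autumn and 18.0 for dawn.
- The substrate left is the charge divided by one plus N, so in this reckoning the bench rule stops working as N comes down towards one. Of these three flasks, winter stands nearest that border.
- This count gives me 0.123 M, 0.270 M and 0.568 M, rising all the way.
- The forecast, slightly apart in the last two values, gives 0.123 M, 0.272 M and 0.572 M, rises all the way, on the ground that “residual substrate is nearly independent of charge”.
- The flasks give 0.124 M, 0.271 M and 0.570 M, rises all the way.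

    2 substrate → product (k = 0.0219 L mol⁻¹ s⁻¹)

- In winter, the 6.0 min stands against a first half-life of 1.27 min, a ratio of 4.72, near the count of 4.51, which leaves 18.1% against the 17% in the flask. Dawn at 3.00 min is reckoned at a count of 9.02, which leaves 9.98% of its charge, and the dawn flask then holds 9.56% of its charge as substrate.

Readings and results are calculated for an exercise, noise included.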